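## Analysis of the target

The target (36) is an N-unsubstituted 3-acyltetramic acid, drawn as its C4 enol. Its C5 is (S) and carries an (R)-1-hydroxyethyl group, the pattern of L-threonine. The acyl carbonyl joins it to C1 of a cis-fused octalin.

The decalin is numbered C1 (quaternary: methyl and acyl), C2 ((1E,3E)-penta-1,3-dienyl), C3=C4, ring-fusion carbons C4a and C8a, and C6 (methyl). Ring A is the cyclohexene C1–C2–C3–C4–C4a–C8a and ring B the cyclohexane C4a–C5–C6–C7–C8–C8a. The same locants are used below for the bridged precursors.

On ring A the acyl group at C1, the dienyl group at C2 and the hydrogens at C4a and C8a lie on one face; the C1 methyl, C5 and C8 lie on the other. On ring B the C6 hydrogen is cis to both ring-fusion hydrogens.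

The sensitive groups are the conjugated diene (acid, electrophilic oxidants, radical chains) and the acidic, chelating tricarbonyl unit, whose C5 can epimerise in base.

Three things make the synthesis hard. C1 is quaternary and flanked by two stereocentres. The ring fusion is cis. The C6 methyl is judged to be axial in the less strained chair–chair form of this cis-decalin (C1 equatorial on ring B), so C6 cannot be left to equilibrate and must be set kinetically.

The strategy rests on the C3=C4 double bond lying directly next to the cis ring-fusion carbon C4a, with C1 and C2 contiguous on ring A. This is the imprint of a 2-alkenylbicyclo[2.2.2]oct-5-en-2-ol in which ring A already exists as the boat ring (bridges C1–C2 and C4=C4a, bridgeheads C3 and C8a) and C7 is a carbinol carbon on the third bridge, bonded to C3.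

## Retrosynthetic reasoning

**Heterocycle.** 36 is traced to its silyl ether 35, and 35 to β-ketoamide 34 by cutting the C3–C4 bond of the tetramic acid (Lacey–Dieckmann closure). 34 is cut at the amide bond into β-keto thioester 31 and O-silylated L-threonine methyl ester 33, made from 32. Both heteroatom-bearing stereocentres are thus bought, and the acidic, chelating ring appears only at the end. The forward closure must be fast enough that the threonine α-carbon is not enolised.

**Acyl chain.** 31 is cut between the C1 acyl carbon and its α-methylene, giving aldehyde 28 and thioacetate 29 (aldol addition, then oxidation through 30). A C1 carboxylic acid was not chosen as the branching point: acid derivatives on this neopentyl quaternary carbon resist Claisen-type acylation, whereas the aldehyde accepts a small thioester enolate. 28 comes from alcohol 27 and silyl ether 26.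

**Diene.** 26 is cut at the double bond adjacent to C2 into tetrazolyl sulfone 24 and enal 25 (Julia–Kocienski olefination). The sulfone sits on the decalin for two reasons: a C2 aldehyde would be β,γ-unsaturated and epimerisable under base, and an alkyl sulfone with an enal is the E-selective pairing. The diene is introduced only after all tin hydride and strong-base steps. 24 goes back through sulfide 23 and alcohol 22 to the bis-silyl ether 21.

**C7 oxygen.** 21 is traced to ketone 18 through alcohol 19 and xanthate 20. The C7 carbonyl is the trace left by the key step. It is removed at once because it makes C6 epimerisable.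

**Ring B (key disconnection).** 18 is opened by a retro-oxy-Cope step: C4a–C5 is cut and C3–C7 is reconnected, giving the bicyclic tertiary carbinol 15. This removes ring B and the C4a and C6 stereocentres. What remains is a rigid bicyclo[2.2.2]octene in which C1, C2 and C8a are already fixed. The forward reaction must form C4a–C5 on the face of the alkene bridge turned toward the carbinol bridge, and must then protonate C6 from the convex face.

**Carbinol and third bridge.** 15 comes from ketone 13 and isopropenylmagnesium bromide 14, added from the alkene face. 13 is the hydrolysis product of ketal 12, which comes from alcohol 10 through xanthate 11. The oxygen at C8 has to go because the cycloaddition places the dienone carbonyl at C8 and the masked carbonyl at C7, the reverse of what the rearrangement needs. The two silyl ethers of 10 go back through 9 to triol 8, where the two arms are told apart by hindrance (the C1 arm is neopentyl). 8 comes from cycloadduct 7 by hydride reduction of the ketone and of the lactone acetal.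

**Bicyclic core.** 7 is cut at C1–C8a and C2–C3 into masked o-benzoquinone 6, made in the flask from phenol 5, and butenolide 4 (Diels–Alder reaction). This one step sets C1, C2 and C8a, with absolute configuration taken from the acetal carbon of 4. 4 comes from lactol 2 and menthol 3, and 2 from furoic acid 1 by photooxygenation. The cycloaddition must join the methyl-bearing carbon of 4 to the ring carbon next to the dienone carbonyl, with the lactone under the diene.

## Alternatives that were turned down

**Alternative 1:** Ring A is cut at C2–C3, and the dienyl group is folded back into a skipped hexa-1,4-dienyl arm on C1, giving vinyl iodide A2.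
- Key step: zerovalent palladium (from Pd(OAc)2, PPh3, Ag2CO3) inserts into the (Z)-vinyl iodide on C4a of A2, adds 6-exo to the proximal alkene to form C2–C3, and loses a β-hydride from the doubly allylic methylene, giving dienyl ester A1.
- For: ring A, the C2 centre and the diene arise in one operation. C1 is already an ester, so the end game from A1 would be shorter than from 21. C6 is carried in as a fixed centre. On these points it is stronger than the chosen route.
- Against: C2 is created by the facial choice of an alkene attached to an acyclic quaternary carbon. β-Hydride loss toward C2–H would pull the new double bond into conjugation with C3=C4 instead. The skipped diene is prone to isomerisation by palladium hydride. The quaternary C1 of A2 has to be built in an open chain next to C8a.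
- Comparison: the chosen route sets C1, C2 and C8a in a single endo cycloaddition under auxiliary control and C4a by the geometry of a rearrangement. It pays for this with a longer functional-group sequence afterwards.

**Alternative 2:** C1–C2 is cut and C4 is tied through oxygen to the C1 carboxyl carbon, giving the cis-fused six-membered lactone A4 with a hepta-1,3,5-trienyl group on C4.
- Key step: A4 is enolised and O-silylated (LiN(iPr)2, Me3SiCl) and warmed. An Ireland–Claisen [3,3] shift forms C1–C2, breaks C4–O and contracts the lactone to ring A, giving acid A3.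
- For: the quaternary C1 and C2 are formed together, with chirality transfer from the C4 carbinol through a ring-constrained boat. C1 emerges at the acid level and C6 is fixed beforehand. In creating C1 and C2 stereospecifically in one event it is as strong as the chosen cycloaddition.
- Against: A4 is an allylic ester of a heptatrienyl carbinol and should ionise, transpose or eliminate easily. The triene must survive strong base, and the extended polyene offers vinylogous shift pathways. The trienyl group must sit on the concave face of the lactone. The hindered acid A3 is a poor starting point for the β-ketoamide.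
- Comparison: the chosen route keeps the diene out of the molecule until the carbon skeleton is finished and enters the acyl chain through an aldehyde. In exchange it needs a kinetic protonation at C6.

**Alternative 3:** C4–C4a is cut. Ring B is a cyclohexene (C4a=C5) carrying the fully substituted C1–C2 unit with a (Z)-vinyl iodide, compound A6.
- Key step: zerovalent palladium (from Pd(OAc)2, PPh3, HCO2Na) inserts into the C–I bond of A6 and adds across C4a=C5, forming C4–C4a and a cis-fused ring A. The C5–palladium bond has no syn β-hydrogen and is reduced by formate, giving ester A5.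
- For: the cis fusion follows from the tether. C6 is present from the start. There is no C7 oxygen to remove and C1 is an ester. On C6 and on ring B economy it is stronger than the chosen route.
- Against: A6 needs the contiguous C1 (quaternary), C2 and C8a centres assembled without a ring to direct them, and C6 placed 1,4 across ring B. Reduction of the vinylpalladium before it cyclises onto the ring alkene is a likely leak. A5 still carries only a silyloxymethyl group at C2, so the diene must be built afterwards as in the chosen route.
- Comparison: the chosen route reaches the same C1–C2–C8a array in one cycloaddition from a phenol and a butenolide. It accepts three extra steps in ring B and a kinetically set C6 as the price.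

Key step: step 11

Assumption: the (5S) acetal epimer 4 is taken to be the one that crystallises, as in the 3-unsubstituted series; the carbinol centres at C8 (8–11), at C7 (19, 20) and in 30 are transient and are drawn with the expected or an arbitrary configuration.

## Route

Step 1
Reactants: 1 3-methylfuran-2-carboxylic acid
Product: 2 5-hydroxy-3-methylfuran-2(5H)-one (racemic lactol)
Conditions: O2, hν (visible), rose bengal (cat.), MeOH, 0 °C
Reagents that add atoms: oxygen, O=O
Why: Singlet oxygen adds [4+2] across C2 and C5 of the furan, and the endoperoxide fragments with loss of CO2 (decarboxylative photooxygenation of a 2-furoic acid), which leaves the lactone carbonyl next to the methyl-bearing carbon.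

Step 2
Reactants: 2 5-hydroxy-3-methylfuran-2(5H)-one; 3 (+)-menthol, (1S,2R,5S)-2-isopropyl-5-methylcyclohexan-1-ol
Product: 4 (5S)-3-methyl-5-[(1S,2R,5S)-menthyloxy]furan-2(5H)-one
Conditions: CSA (cat.), toluene, reflux, azeotropic removal of water; crystallisation from hexane, mother liquor re-equilibrated with CSA
Reagents that add atoms: none
Why: Acid-catalysed acetalisation of the pseudo-acid; the two acetal epimers interconvert under acid, so the crystalline (5S) epimer can be harvested with recycling of the other. This acetal centre later fixes the absolute configuration of the carbocycle.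

Step 3
Reactants: 5 2-methoxyphenol; 4 (5S)-3-methyl-5-menthyloxyfuran-2(5H)-one
Product: 7 endo cycloadduct: bicyclo[2.2.2]oct-5-ene (bridgeheads C3 and C8a) with a C8 ketone, a C7 dimethyl ketal, a methyl group on C1 and the menthyloxy-γ-lactone fused at C1–C2 syn to the alkene bridge (lactone carbonyl on C1, acetal carbon on C2), via masked o-benzoquinone 6 (not isolated)
Conditions: PhI(OAc)2, MeOH, 4 (3 equiv, excess recovered), slow addition of 5, 0 °C → 50 °C
Reagents that add atoms: methanol, CO
Why: Oxidative dearomatisation gives dienone 6, which is trapped in a Diels–Alder reaction before it dimerises. As with acrylates and methacrylates, the carbonyl-bearing carbon of the dienophile should bond to the ring carbon next to the dienone carbonyl, which puts the quaternary C1 on C8a. Endo approach places the lactone under the new alkene bridge, and attack anti to the menthyloxy group sets C1, C2 and C8a in the absolute sense.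

Step 4
Reactants: 7 cycloadduct
Product: 8 triol: C8 carbinol, hydroxymethyl groups on C1 and C2 (both syn to the alkene bridge), C7 dimethyl ketal
Conditions: LiAlH4, THF, 0 °C → 40 °C; aqueous NaOH work-up
Reagents that add atoms: none
Why: Hydride reduces the C8 ketone and the acyl acetal: the lactone carbonyl becomes the C1 hydroxymethyl group, and the acetal carbon becomes the C2 hydroxymethyl group with release of menthol. The dimethyl ketal and the alkene are inert.

Step 5
Reactants: 8 triol
Product: 9 C2-arm tert-butyldimethylsilyl ether of 8
Conditions: TBSCl (1.05 equiv), imidazole, CH2Cl2/DMF, −20 °C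
Reagents that add atoms: tert-butyldimethylsilyl chloride, CC(C)(C)[Si](C)(C)Cl
Why: Kinetic silylation should pick the least hindered hydroxyl: the C2 arm hangs from a methine, the C1 arm is neopentyl, and the C8 carbinol is secondary and flanked by the ketal.

Step 6
Reactants: 9 mono-silyl ether
Product: 10 C2-arm TBS ether, C1-arm tert-butyldiphenylsilyl ether, free C8 carbinol
Conditions: TBDPSCl, imidazole, DMAP (cat.), DMF, 40 °C
Reagents that add atoms: tert-butyldiphenylsilyl chloride, CC(C)(C)[Si](Cl)(c1ccccc1)c1ccccc1
Why: The remaining primary hydroxyl is silylated in preference to the hindered secondary one. TBDPS is chosen because it survives the later acidic removal of the TBS group and can be removed by fluoride in the presence of the diene.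

Step 7
Reactants: 10 C8 carbinol
Product: 11 C8 O-alkyl S-methyl dithiocarbonate (xanthate)
Conditions: NaH, imidazole (cat.), THF, 0 °C; CS2; MeI, rt
Reagents that add atoms: carbon disulfide, S=C=S; iodomethane, CI
Why: Standard xanthate formation; it works on hindered secondary alkoxides, and the silyl ethers lie on the far side of the bicycle.

Step 8
Reactants: 11 xanthate
Product: 12 C8-methylene bicyclo[2.2.2]oct-5-ene, C7 dimethyl ketal
Conditions: Bu3SnH (0.5 M), AIBN (cat.), toluene, 100 °C
Reagents that add atoms: none
Why: Barton–McCombie deoxygenation. The secondary C8 radical is homoallylic to C4a=C4, but its rearrangement through a cyclopropylcarbinyl radical leads to a more strained, unstabilised radical, and a high tin hydride concentration should trap it first.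

Step 9
Reactants: 12 dimethyl ketal
Product: 13 bicyclo[2.2.2]oct-5-en-2-one with the carbonyl at C7
Conditions: oxalic acid, wet SiO2, CH2Cl2, rt
Reagents that add atoms: water, O
Why: Mild hydrolysis of an unhindered dimethyl ketal, which is far faster than cleavage of the primary TBS ether.

Step 10
Reactants: 13 C7 ketone; 14 isopropenylmagnesium bromide
Product: 15 tertiary carbinol: 2-isopropenylbicyclo[2.2.2]oct-5-en-2-ol with the isopropenyl group syn to the alkene bridge and both silyloxymethyl arms syn to the alkene bridge
Conditions: CeCl3 (anhydrous), THF, −78 °C; 14, then 13, −78 °C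
Reagents that add atoms: none
Why: The organocerium reagent adds 1,2 without enolising C8. Attack should come from the alkene side, because the other face of C7 is screened by C2–H and the C1 methyl on the saturated bridge; this sets C7 with the isopropenyl group where the rearrangement needs it.

Step 11
Reactants: 15 tertiary carbinol
Product: 18 cis-fused decalin C7 ketone (6-methyl, C3=C4, silyloxymethyl arms on C1 and C2), via potassium alkoxide 16 (not isolated), via potassium enolate 17 (not isolated)
Conditions: KH, 18-crown-6, THF, 0 °C → rt; then −78 °C, 2,6-di-tert-butyl-4-methylphenol in THF; aq NH4Cl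
Reagents that add atoms: none
Why: KH with 18-crown-6 turns 15 into the dissociated alkoxide 16, in which the C3–C7 bond is weakened, so the 1,5-diene formed by the isopropenyl group and the C4=C4a bridge undergoes an anionic oxy-Cope [3,3] shift near room temperature. The bicyclic frame enforces a boat transition state: the isopropenyl CH2 (future C5) bonds to C4a on the face turned toward the carbinol bridge while C3–C7 breaks, so ring B closes by sigmatropic reorganisation and not by an exo or endo attack, and C3=C4 emerges from the old bridgehead. The closest known reaction is the rearrangement of 2-alkenylbicyclo[2.2.2]oct-5-en-2-ols to cis-fused octalones. C4a is controlled by the frame: C5 and C8 both descend from the same bridge, so the fusion can only be cis, while C1, C2 and C8a are carried over unchanged. C6 is set when enolate 17 is protonated at −78 °C: ring A covers the concave face, so the bulky phenol should deliver the proton to the convex face and place H6 cis to H4a and H8a. The step needs the isopropenyl group syn to the alkene bridge, which step 10 secures. It also needs a strictly kinetic quench, because the wanted C6 epimer is judged the less stable one; the hindered phenoxide left behind is a poor base for re-enolisation, and 18 is reduced in the next step without storage.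

Step 12
Reactants: 18 C7 ketone
Product: 19 C7 alcohol (either carbinol epimer serves)
Conditions: LiAlH4, Et2O, −78 °C
Reagents that add atoms: none
Why: Fast, non-equilibrating hydride reduction removes the carbonyl that makes C6 epimerisable; the new carbinol centre is deleted two steps later.

Step 13
Reactants: 19 C7 alcohol
Product: 20 C7 xanthate
Conditions: NaH, imidazole (cat.), THF, 0 °C; CS2; MeI, rt
Reagents that add atoms: carbon disulfide, S=C=S; iodomethane, CI
Why: Xanthate formation on a secondary alkoxide; with C7 now sp3 there is no enolisable position left next to C6.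

Step 14
Reactants: 20 xanthate
Product: 21 (1,6-dimethyl) cis-octalin with CH2OTBS on C2 and CH2OTBDPS on C1
Conditions: Bu3SnH (0.5 M), AIBN (cat.), toluene, 100 °C
Reagents that add atoms: none
Why: Barton–McCombie deoxygenation. Closure of the C7 radical onto C3=C4 would have to build a strained bridged ring and should lose to hydrogen transfer at high tin hydride concentration.

Step 15
Reactants: 21 bis-silyl ether
Product: 22 C2 hydroxymethyl compound (C1 arm still TBDPS-protected)
Conditions: CSA (cat.), MeOH/CH2Cl2, 0 °C
Reagents that add atoms: none
Why: Acid-catalysed methanolysis removes a primary TBS ether much faster than a TBDPS ether, all the more so a neopentyl one.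

Step 16
Reactants: 22 primary alcohol
Product: 23 C2-methylene 1-phenyl-1H-tetrazol-5-yl sulfide
Conditions: 1-phenyl-1H-tetrazole-5-thiol, PPh3, DIAD, THF, 0 °C → rt
Reagents that add atoms: 1-phenyl-1H-tetrazole-5-thiol, Sc1nnnn1-c1ccccc1
Why: Mitsunobu thioetherification of a primary alcohol; it proceeds by SN2 displacement at the CH2 group, so C2 is not touched.

Step 17
Reactants: 23 sulfide
Product: 24 C2-methylene 1-phenyl-1H-tetrazol-5-yl sulfone
Conditions: (NH4)6Mo7O24·4H2O (cat.), H2O2 (30%), EtOH, 0 °C → rt
Reagents that add atoms: hydrogen peroxide, OO
Why: Molybdate-catalysed oxidation of sulfide to sulfone, which is faster than epoxidation of an unactivated cis-disubstituted ring alkene.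

Step 18
Reactants: 24 sulfone; 25 (E)-but-2-enal
Product: 26 C2 (1E,3E)-penta-1,3-dienyl octalin, C1 arm TBDPS-protected
Conditions: KHMDS, DME, −60 °C; then 25, −60 °C → rt
Reagents that add atoms: none
Why: Julia–Kocienski olefination: the sulfonyl anion adds 1,2 to the enal, and Smiles rearrangement with loss of SO2 and the tetrazolone gives the new double bond. The pairing of an alkyl phenyltetrazolyl sulfone with an enal in a polar ether favours E, and the geometry of 25 is carried through.

Step 19
Reactants: 26 silyl ether
Product: 27 C1 hydroxymethyl dienyl octalin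
Conditions: TBAF, THF, 40 °C
Reagents that add atoms: none
Why: Fluoride cleaves the neopentyl TBDPS ether under conditions that leave the diene untouched.

Step 20
Reactants: 27 neopentyl alcohol
Product: 28 C1 carbaldehyde
Conditions: Dess–Martin periodinane, pyridine, CH2Cl2, 0 °C → rt
Reagents that add atoms: none
Why: Neutral, buffered oxidation of a primary alcohol; the aldehyde sits on a quaternary carbon and cannot epimerise.

Step 21
Reactants: 28 aldehyde; 29 S-tert-butyl ethanethioate
Product: 30 β-hydroxy thioester (mixture of carbinol epimers)
Conditions: LiN(iPr)2, 29, THF, −78 °C; then 28; aq NH4Cl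
Reagents that add atoms: none
Why: Aldol addition of a small lithium thioester enolate to the hindered but non-enolisable aldehyde; the new carbinol centre is oxidised away in the next step.

Step 22
Reactants: 30 β-hydroxy thioester
Product: 31 β-keto thioester
Conditions: Dess–Martin periodinane, pyridine, CH2Cl2, 0 °C → rt
Reagents that add atoms: none
Why: Oxidation of the secondary alcohol to the 1,3-dicarbonyl compound under non-basic conditions that spare the diene.

Step 23
Reactants: 32 L-threonine methyl ester hydrochloride
Product: 33 O-tert-butyldimethylsilyl-L-threonine methyl ester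
Conditions: TBSCl, imidazole, DMF, rt; aqueous work-up
Reagents that add atoms: tert-butyldimethylsilyl chloride, CC(C)(C)[Si](C)(C)Cl
Why: O-Silylation of the secondary alcohol; any N–Si bond formed is hydrolysed on work-up, and neither stereocentre is touched.

Step 24
Reactants: 31 β-keto thioester; 33 amino ester
Product: 34 β-ketoamide
Conditions: AgOCOCF3, Et3N, THF, 0 °C
Reagents that add atoms: none
Why: Silver-assisted aminolysis of the thioester: the thiophilic metal activates the C–S bond so that the amine is acylated at 0 °C without base-mediated enolisation of the amino ester.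

Step 25
Reactants: 34 β-ketoamide
Product: 35 3-acyltetramic acid, O-silylated at the side-chain hydroxyl
Conditions: KOtBu, tBuOH, rt, 10 min; 1 M HCl
Reagents that add atoms: none
Why: Lacey–Dieckmann cyclisation: the stabilised β-dicarbonyl anion attacks the methyl ester and the product is held as its delocalised anion. A short reaction time in a hindered alcohol limits enolisation at the threonine α-carbon.

Step 26
Reactants: 35 silyl ether
Product: 36 target
Conditions: HF (48% aq), MeCN, 0 °C
Reagents that add atoms: none
Why: Fluoride-assisted cleavage of the secondary TBS ether under mildly acidic conditions that the diene and the acyltetramic acid tolerate.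

## Compound list

1 | 3-methylfuran-2-carboxylic acid | Cc1ccoc1C(=O)O | starting material
2 | 5-hydroxy-3-methylfuran-2(5H)-one | CC1=CC(O)OC1=O | intermediate
3 | (+)-menthol | CC(C)[C@H]1CC[C@H](C)C[C@@H]1O | starting material
4 | (5S)-3-methyl-5-[(1S,2R,5S)-menthyloxy]furan-2(5H)-one | CC1=C[C@@H](O[C@H]2C[C@@H](C)CC[C@@H]2C(C)C)OC1=O | intermediate
5 | 2-methoxyphenol | COc1ccccc1O | starting material
6 | 6,6-dimethoxycyclohexa-2,4-dien-1-one | COC1(OC)C=CC=CC1=O | intermediate
7 | endo cycloadduct (C8 ketone, C7 dimethyl ketal, menthyloxy lactone on C1–C2) | O=C1O[C@H](O[C@H]4C[C@@H](C)CC[C@@H]4C(C)C)[C@H]2[C@H]3C=C[C@H](C(=O)C3(OC)OC)[C@@]12C | intermediate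
8 | triol (C8 carbinol, C1 and C2 hydroxymethyl, C7 ketal) | OC[C@H]2[C@H]3C=C[C@H]([C@@H](O)C3(OC)OC)[C@@]2(C)CO | intermediate
9 | C2-arm TBS ether | CC(C)(C)[Si](C)(C)OC[C@H]2[C@H]3C=C[C@H]([C@@H](O)C3(OC)OC)[C@@]2(C)CO | intermediate
10 | C2-arm TBS, C1-arm TBDPS ether, C8 carbinol | CC(C)(C)[Si](C)(C)OC[C@H]2[C@H]3C=C[C@H]([C@@H](O)C3(OC)OC)[C@@]2(C)CO[Si](c4ccccc4)(c5ccccc5)C(C)(C)C | intermediate
11 | C8 xanthate | CC(C)(C)[Si](C)(C)OC[C@H]2[C@H]3C=C[C@H]([C@@H](OC(=S)SC)C3(OC)OC)[C@@]2(C)CO[Si](c4ccccc4)(c5ccccc5)C(C)(C)C | intermediate
12 | C8-methylene C7 dimethyl ketal | CC(C)(C)[Si](C)(C)OC[C@H]2[C@H]3C=C[C@H](CC3(OC)OC)[C@@]2(C)CO[Si](c4ccccc4)(c5ccccc5)C(C)(C)C | intermediate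
13 | bicyclic C7 ketone | CC(C)(C)[Si](C)(C)OC[C@H]2[C@H]3C=C[C@H](CC3=O)[C@@]2(C)CO[Si](c4ccccc4)(c5ccccc5)C(C)(C)C | intermediate
14 | isopropenylmagnesium bromide | CC(=C)[Mg]Br | starting material
15 | 2-isopropenylbicyclo[2.2.2]oct-5-en-2-ol (key precursor) | CC(C)(C)[Si](C)(C)OC[C@H]2[C@H]3C=C[C@H](C[C@]3(O)C(C)=C)[C@@]2(C)CO[Si](c4ccccc4)(c5ccccc5)C(C)(C)C | intermediate
16 | potassium alkoxide of 15 | CC(C)(C)[Si](C)(C)OC[C@H]2[C@H]3C=C[C@H](C[C@]3([O-])C(C)=C)[C@@]2(C)CO[Si](c4ccccc4)(c5ccccc5)C(C)(C)C.[K+] | intermediate
17 | potassium C6=C7 enolate of the cis-decalin | CC(C)(C)[Si](C)(C)OC[C@H]2C=C[C@@H]3CC(C)=C([O-])C[C@@H]3[C@@]2(C)CO[Si](c4ccccc4)(c5ccccc5)C(C)(C)C.[K+] | intermediate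
18 | cis-decalin C7 ketone | CC(C)(C)[Si](C)(C)OC[C@H]2C=C[C@@H]3C[C@H](C)C(=O)C[C@@H]3[C@@]2(C)CO[Si](c4ccccc4)(c5ccccc5)C(C)(C)C | intermediate
19 | C7 alcohol | CC(C)(C)[Si](C)(C)OC[C@H]2C=C[C@@H]3C[C@H](C)[C@H](O)C[C@@H]3[C@@]2(C)CO[Si](c4ccccc4)(c5ccccc5)C(C)(C)C | intermediate
20 | C7 xanthate | CC(C)(C)[Si](C)(C)OC[C@H]2C=C[C@@H]3C[C@H](C)[C@H](OC(=S)SC)C[C@@H]3[C@@]2(C)CO[Si](c4ccccc4)(c5ccccc5)C(C)(C)C | intermediate
21 | deoxygenated bis-silyl ether | CC(C)(C)[Si](C)(C)OC[C@H]2C=C[C@@H]3C[C@H](C)CC[C@@H]3[C@@]2(C)CO[Si](c4ccccc4)(c5ccccc5)C(C)(C)C | intermediate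
22 | C2 hydroxymethyl compound | OC[C@H]2C=C[C@@H]3C[C@H](C)CC[C@@H]3[C@@]2(C)CO[Si](c4ccccc4)(c5ccccc5)C(C)(C)C | intermediate
23 | phenyltetrazolyl sulfide | c1ccccc1-n1nnnc1SC[C@H]2C=C[C@@H]3C[C@H](C)CC[C@@H]3[C@@]2(C)CO[Si](c4ccccc4)(c5ccccc5)C(C)(C)C | intermediate
24 | phenyltetrazolyl sulfone | O=S(=O)(C[C@H]2C=C[C@@H]3C[C@H](C)CC[C@@H]3[C@@]2(C)CO[Si](c4ccccc4)(c5ccccc5)C(C)(C)C)c1nnnn1-c1ccccc1 | intermediate
25 | (E)-but-2-enal | C/C=C/C=O | starting material
26 | dienyl octalin, C1 arm TBDPS-protected | C/C=C/C=C/[C@H]2C=C[C@@H]3C[C@H](C)CC[C@@H]3[C@@]2(C)CO[Si](c4ccccc4)(c5ccccc5)C(C)(C)C | intermediate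
27 | C1 hydroxymethyl dienyl octalin | C/C=C/C=C/[C@H]2C=C[C@@H]3C[C@H](C)CC[C@@H]3[C@@]2(C)CO | intermediate
28 | C1 carbaldehyde | C/C=C/C=C/[C@H]2C=C[C@@H]3C[C@H](C)CC[C@@H]3[C@@]2(C)C=O | intermediate
29 | S-tert-butyl ethanethioate | CC(=O)SC(C)(C)C | starting material
30 | β-hydroxy thioester | C/C=C/C=C/[C@H]2C=C[C@@H]3C[C@H](C)CC[C@@H]3[C@@]2(C)C(O)CC(=O)SC(C)(C)C | intermediate
31 | β-keto thioester | C/C=C/C=C/[C@H]2C=C[C@@H]3C[C@H](C)CC[C@@H]3[C@@]2(C)C(=O)CC(=O)SC(C)(C)C | intermediate
32 | L-threonine methyl ester hydrochloride | COC(=O)[C@@H](N)[C@@H](C)O.Cl | starting material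
33 | O-TBS-L-threonine methyl ester | COC(=O)[C@@H](N)[C@@H](C)O[Si](C)(C)C(C)(C)C | intermediate
34 | β-ketoamide | C/C=C/C=C/[C@H]2C=C[C@@H]3C[C@H](C)CC[C@@H]3[C@@]2(C)C(=O)CC(=O)N[C@@H]([C@@H](C)O[Si](C)(C)C(C)(C)C)C(=O)OC | intermediate
35 | O-silylated 3-acyltetramic acid | C/C=C/C=C/[C@H]2C=C[C@@H]3C[C@H](C)CC[C@@H]3[C@@]2(C)C(=O)C1=C(O)[C@H]([C@@H](C)O[Si](C)(C)C(C)(C)C)NC1=O | intermediate
36 | CNP0298257.5 | C/C=C/C=C/[C@H]1C=C[C@@H]2C[C@H](C)CC[C@@H]2[C@@]1(C)C(=O)C1=C(O)[C@H]([C@@H](C)O)NC1=O | target

## Step count and least certain steps

Total step count: 26. Longest linear sequence: 25 steps (steps 1–22 and 24–26, from 1 to 36); step 23 is a one-step side branch.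

**Step 11 (key step).** The most likely failure is loss of facial control at C6: proton delivery to the concave face of enolate 17, or re-enolisation of 18 after the quench, either of which drains C6 toward the more stable epimer. Heterolytic cleavage of C3–C7 without recombination is a lesser concern. The fallback replaces proton transfer by hydrogen-atom transfer. Setting out from 15, the enolate is trapped with Me3SiCl to give silyl enol ether F1. NBS in THF at −78 °C converts F1 into the C6 bromo ketone F2. Reduction of F2 with (Me3Si)3SiH and Et3B/O2 in toluene at −78 °C passes through a planar α-keto radical, which should take hydrogen from the bulky silane on the exposed convex face under neutral conditions. The sequence returns to the route at 18.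

**Step 3.** Dimerisation of 6 may outrun its capture by the trisubstituted dienophile 4, and the acetic acid released in methanol may exchange the acetal of 4. The regiochemistry also rests on analogy with open-chain acrylates. The fallback separates generation and capture. Setting out from 5, oxidation in methanol without a trap lets 6 dimerise to the dimer F3. Heating F3 with 4 in mesitylene at about 220 °C in a sealed tube releases 6 slowly by retro-Diels–Alder cleavage into an excess of 4, without methanol or acid. It returns at 7.

**Step 8.** The C8 radical may close onto C4a=C4 and reopen, a homoallyl to cyclopropylcarbinyl rearrangement that would transpose the skeleton to a bicyclo[3.2.1]octene. The fallback avoids a carbon radical at C8. Setting out from 10, the ketal is hydrolysed (oxalic acid, wet SiO2) to the α-hydroxy ketone F4, which is acetylated at once (Ac2O, pyridine, DMAP) to the α-acetoxy ketone F5. SmI2 in THF/MeOH at −78 °C then removes the acetate by electron transfer to the carbonyl and β-elimination to a samarium enolate. It returns at 13.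

**Step 18.** The E selectivity at the new double bond may erode, or the sulfonyl anion may add in conjugate fashion to 25. The fallback builds the diene by stereospecific coupling. Setting out from 22, Dess–Martin oxidation gives aldehyde F6, used cold and at once. Takai olefination (CrCl2, CHI3, THF, 0 °C) gives the (E)-vinyl iodide F7. Suzuki coupling of F7 with (E)-prop-1-enylboronic acid pinacol ester (Pd(PPh3)4, aq K3PO4, THF) returns to the route at 26.

**Step 25.** The threonine α-carbon may epimerise by ester enolisation before ring closure, or silanolate may be lost by β-elimination. The fallback drops the protecting group. Setting out from 31 and the free base of 32, silver-assisted aminolysis (AgOCOCF3, Et3N) gives the hydroxy β-ketoamide F8. Cyclisation of F8 with NaOMe in MeOH at rt has no leaving group for elimination, and the deprotonated hydroxyl disfavours a further deprotonation next to it. It arrives directly at 36 and saves step 26.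

## Further compounds

F1 | step 11 | trimethylsilyl enol ether (C6=C7) of 18 | CC(C)(C)[Si](C)(C)OC[C@H]2C=C[C@@H]3CC(C)=C(O[Si](C)(C)C)C[C@@H]3[C@@]2(C)CO[Si](c4ccccc4)(c5ccccc5)C(C)(C)C
F2 | step 11 | 6-bromo-6-methyl C7 ketone | CC(C)(C)[Si](C)(C)OC[C@H]2C=C[C@@H]3C[C@](Br)(C)C(=O)C[C@@H]3[C@@]2(C)CO[Si](c4ccccc4)(c5ccccc5)C(C)(C)C
F3 | step 3 | Diels–Alder dimer of 6 (racemic, one enantiomer drawn) | O=C1C=C[C@H]2[C@@H](C1(OC)OC)[C@H]1C=C[C@@H]2C(=O)C1(OC)OC
F4 | step 8 | C8-hydroxy C7 ketone | CC(C)(C)[Si](C)(C)OC[C@H]2[C@H]3C=C[C@H]([C@@H](O)C3=O)[C@@]2(C)CO[Si](c4ccccc4)(c5ccccc5)C(C)(C)C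
F5 | step 8 | C8-acetoxy C7 ketone | CC(C)(C)[Si](C)(C)OC[C@H]2[C@H]3C=C[C@H]([C@@H](OC(C)=O)C3=O)[C@@]2(C)CO[Si](c4ccccc4)(c5ccccc5)C(C)(C)C
F6 | step 18 | C2 carbaldehyde | O=C[C@H]2C=C[C@@H]3C[C@H](C)CC[C@@H]3[C@@]2(C)CO[Si](c4ccccc4)(c5ccccc5)C(C)(C)C
F7 | step 18 | C2 (E)-2-iodovinyl compound | I/C=C/[C@H]2C=C[C@@H]3C[C@H](C)CC[C@@H]3[C@@]2(C)CO[Si](c4ccccc4)(c5ccccc5)C(C)(C)C
F8 | step 25 | β-ketoamide with free threonine hydroxyl | C/C=C/C=C/[C@H]2C=C[C@@H]3C[C@H](C)CC[C@@H]3[C@@]2(C)C(=O)CC(=O)N[C@@H]([C@@H](C)O)C(=O)OC
A1 | alternative 1 | cis-decalin methyl ester with the pentadienyl group | C/C=C/C=C/[C@H]1C=C[C@@H]2C[C@H](C)CC[C@@H]2[C@@]1(C)C(=O)OC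
A2 | alternative 1 | (Z)-vinyl iodide with the hexa-1,4-dienyl arm on C1 | I/C=C\[C@@H]1C[C@H](C)CC[C@@H]1[C@@](C)(C(=O)OC)/C=C/C/C=C/C
A3 | alternative 2 | cis-decalin C1 carboxylic acid with the pentadienyl group | C/C=C/C=C/[C@H]1C=C[C@@H]2C[C@H](C)CC[C@@H]2[C@@]1(C)C(=O)O
A4 | alternative 2 | cis-fused six-membered lactone with a heptatrienyl group on C4 (C1 epimer immaterial) | O=C1O[C@H](/C=C/C=C/C=C/C)[C@@H]2C[C@H](C)CC[C@@H]2[C@@H]1C
A5 | alternative 3 | cis-decalin methyl ester with a silyloxymethyl group at C2 | CC(C)(C)[Si](C)(C)OC[C@H]1C=C[C@@H]2C[C@H](C)CC[C@@H]2[C@@]1(C)C(=O)OC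
A6 | alternative 3 | cyclohexene with the (Z)-vinyl iodide side chain | I/C=C\[C@H](CO[Si](C)(C)C(C)(C)C)[C@](C)(C(=O)OC)[C@H]1CC[C@@H](C)C=C1
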